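**Assumption:** the target has no stereocentre and no stereogenic double bond, so it is made as the single achiral compound drawn and no stereocontrol is needed. 1,2,3,4-Tetramethoxybenzene and 2-bromo-5-hydroxy-4-methoxybenzaldehyde (6-bromoisovanillin) are taken as catalogue chemicals.

## Retrosynthetic overview

- The C2–C1′ bond is cut last: a C2-zincated 5,6,7,8-tetramethoxychromone (a masked aroyl anion / β-acylvinyl anion, nucleophilic at the carbon that is normally the electrophilic one) is coupled with the electrophilic C–Br carbon of 4-bromo-6-methoxyresorcinol, without protecting groups.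
- The chromone comes from 2-hydroxy-3,4,5,6-tetramethoxyacetophenone and DMF-DMA; the acetophenone from 2,3,4,5-tetramethoxyphenol; the phenol from 1,2,3,4-tetramethoxybenzene by ortho-lithiation, borylation and oxidation.
- The bromoresorcinol comes from 6-bromoisovanillin by Baeyer–Villiger (Dakin-type) oxidation.
- Ring order: the A and B rings are bought as benzenes; the pyranone (C ring) is the only ring formed, in step 3; the B ring is attached in the last step.

## Route

**Step 1**
Reactants: 1 1,2,3,4-tetramethoxybenzene
Product: 4 2,3,4,5-tetramethoxyphenol, via aryllithium 2 (not isolated), via dimethyl arylboronate 3 (not isolated)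
Conditions: n-BuLi, TMEDA, THF, 0 °C; B(OMe)3, −78 °C → rt; AcOH, 30% H2O2, 0 °C → rt; Na2S2O3 quench
Reagents that add atoms: hydrogen peroxide OO (the phenol oxygen of 4); n-butyllithium [Li]CCCC (Li of 2 only); trimethyl borate COB(OC)OC (B(OMe)2 of 3 only)
Why: Methoxy-directed ortho-lithiation at the only kind of ring C–H, borate trapping and peroxide ipso-oxidation of the aryl–boron bond (1,2-aryl shift from B to O) give the phenol; no stereocentre is formed.

**Step 2**
Reactants: 4 2,3,4,5-tetramethoxyphenol
Product: 5 1-(2-hydroxy-3,4,5,6-tetramethoxyphenyl)ethan-1-one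
Conditions: AcOH, BF3·OEt2, 90 °C; aq. NaOAc work-up
Reagents that add atoms: acetic acid CC(=O)O
Why: BF3-mediated Friedel–Crafts/Fries-type C-acetylation can only go to the single free ring position, which is ortho to the OH, and aryl methyl ethers are not cleaved by BF3·OEt2 in AcOH at this temperature.

**Step 3**
Reactants: 5 1-(2-hydroxy-3,4,5,6-tetramethoxyphenyl)ethan-1-one
Product: 7 5,6,7,8-tetramethoxy-4H-chromen-4-one, via enaminone 6 (not isolated)
Conditions: DMF-DMA, toluene, 100 °C; evaporate; conc. HCl, CH2Cl2, 40 °C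
Reagents that add atoms: N,N-dimethylformamide dimethyl acetal COC(OC)N(C)C
Why: Condensation of the methyl ketone with the amide acetal gives the (E)-enaminone, and acid then drives 6-endo addition of the phenol oxygen with loss of dimethylamine (enaminone chromone synthesis), closing the pyranone ring.

**Step 4**
Reactants: 8 2-bromo-5-hydroxy-4-methoxybenzaldehyde
Product: 10 4-bromo-6-methoxybenzene-1,3-diol, via aryl formate 9 (not isolated)
Conditions: mCPBA, CH2Cl2, 0 °C → rt; aq. Na2S2O3/NaHCO3 wash; cat. HCl, MeOH, rt
Reagents that add atoms: meta-chloroperoxybenzoic acid OOC(=O)c1cccc(Cl)c1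
Why: Baeyer–Villiger (Dakin-type) oxidation in which the electron-rich aryl group (OMe para to CHO) migrates to oxygen; the formate keeps the new phenol masked until the peracid is washed out and is then methanolysed, with C–Br and OMe untouched and the substitution pattern fixed by the starting material.

**Step 5**
Reactants: 7 5,6,7,8-tetramethoxy-4H-chromen-4-one; 10 4-bromo-6-methoxybenzene-1,3-diol
Product: 13 2-(2,4-dihydroxy-5-methoxyphenyl)-5,6,7,8-tetramethoxy-4H-chromen-4-one (target), via bis(chromon-2-yl)zinc 11 (not isolated), via bis(chloromagnesium) phenoxide 12 (not isolated)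
Conditions: 7 (1.2 equiv), TMP2Zn·2MgCl2·2LiCl (0.6 equiv), THF, −30 °C, 1 h; 10 (1.0 equiv), MeMgCl (2.0 equiv), THF, −20 → 0 °C; combine, Pd(OAc)2 (3 mol%), SPhos (6 mol%), 50 °C; 1 M HCl work-up
Reagents that add atoms: none
Why: With MgCl2 bound at the C4 carbonyl (chelated by 5-OMe) the TMP–zinc amide removes H-2, giving a C2-zincated chromone that is nucleophilic at the normally electrophilic acyl/Michael carbon, and Pd/SPhos Negishi cross-coupling joins it to the electrophilic C–Br carbon of the bromide, whose phenols are masked in the flask as magnesium phenoxides so that no acidic proton quenches the organozinc (Lewis-acid-assisted directed zincation, then Negishi coupling; no stereocentre is formed).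

## Compound list

1 | 1,2,3,4-tetramethoxybenzene | COc1ccc(OC)c(OC)c1OC | starting material
2 | (2,3,4,5-tetramethoxyphenyl)lithium | [Li]c1cc(OC)c(OC)c(OC)c1OC | intermediate
3 | dimethyl (2,3,4,5-tetramethoxyphenyl)boronate (present as its lithium methoxide ate complex until acidified) | COB(OC)c1cc(OC)c(OC)c(OC)c1OC | intermediate
4 | 2,3,4,5-tetramethoxyphenol | COc1cc(O)c(OC)c(OC)c1OC | intermediate
5 | 1-(2-hydroxy-3,4,5,6-tetramethoxyphenyl)ethan-1-one | CC(=O)c1c(O)c(OC)c(OC)c(OC)c1OC | intermediate
6 | (E)-3-(dimethylamino)-1-(2-hydroxy-3,4,5,6-tetramethoxyphenyl)prop-2-en-1-one | CN(C)/C=C/C(=O)c1c(O)c(OC)c(OC)c(OC)c1OC | intermediate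
7 | 5,6,7,8-tetramethoxy-4H-chromen-4-one | O=c1ccoc2c(OC)c(OC)c(OC)c(OC)c12 | intermediate
8 | 2-bromo-5-hydroxy-4-methoxybenzaldehyde | COc1cc(Br)c(C=O)cc1O | starting material
9 | 2-bromo-5-hydroxy-4-methoxyphenyl formate | COc1cc(Br)c(OC=O)cc1O | intermediate
10 | 4-bromo-6-methoxybenzene-1,3-diol | COc1cc(Br)c(O)cc1O | intermediate
11 | bis(5,6,7,8-tetramethoxy-4-oxo-4H-chromen-2-yl)zinc (MgCl2/LiCl complex) | O=c1cc([Zn]c2cc(=O)c3c(OC)c(OC)c(OC)c(OC)c3o2)oc2c(OC)c(OC)c(OC)c(OC)c12 | intermediate
12 | bis(chloromagnesium) 4-bromo-6-methoxybenzene-1,3-diolate | COc1cc(Br)c(O[Mg]Cl)cc1O[Mg]Cl | intermediate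
13 | 2-(2,4-dihydroxy-5-methoxyphenyl)-5,6,7,8-tetramethoxy-4H-chromen-4-one | COc1cc(-c2cc(=O)c3c(OC)c(OC)c(OC)c(OC)c3o2)c(O)cc1O | target

## Count and risks

Total step count: 5. Longest linear sequence: 4 steps (steps 1, 2, 3, 5: 1 → 4 → 5 → 7 → 13); step 4 is the one-step side branch.

**Most likely to fail: step 5.** The zincation could go to C3 instead of C2; an iodine quench of an aliquot tells which, and C3 metalation would end in the isoflavone isomer. The very electron-rich bis-phenoxide bromide 12 may also add to Pd(0) too slowly or be poorly soluble, leaving 7 and debrominated resorcinol. The fallback sets out from 10 and comes back at 13. Both phenols of 10 are capped with MOMCl/i-Pr2NEt to give 1-bromo-5-methoxy-2,4-bis(methoxymethoxy)benzene F1. This neutral, soluble bromide is coupled under the same Pd/SPhos conditions with zinc reagent 11 (made from 7 as before, no MeMgCl needed) to give 2-[5-methoxy-2,4-bis(methoxymethoxy)phenyl]-5,6,7,8-tetramethoxy-4H-chromen-4-one F2. Both MOM groups are then removed with HCl in MeOH at 50 °C, which leaves the five methyl ethers alone, giving 13.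

**Second: step 2.** Hot BF3·OEt2 on a penta-oxygenated phenol may give partial demethylation next to the new carbonyl, oxidation to quinones, or stop at the O-acetate. The fallback sets out from 4 and comes back at 5, replacing electrophilic acylation by an anionic one. Phenol 4 is converted with MOMCl/i-Pr2NEt into 1,2,3,4-tetramethoxy-5-(methoxymethoxy)benzene F3. n-BuLi in THF at 0 °C lithiates the only ring C–H (flanked by OMOM and OMe) to give [6-(methoxymethoxy)-2,3,4,5-tetramethoxyphenyl]lithium F4. This is acylated with N-methoxy-N-methylacetamide to give 1-[2,3,4,5-tetramethoxy-6-(methoxymethoxy)phenyl]ethan-1-one F5, and cat. HCl in MeOH removes the MOM group to give 5.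

**Third: step 1.** Lithiation may be incomplete, and the electron-rich phenol 4 can be over-oxidised by peroxide to methoxyquinones. The fallback sets out from 1 and comes back at 4, replacing metalation by electrophilic substitution. Vilsmeier–Haack formylation of 1 (POCl3, DMF, 80 °C) gives 2,3,4,5-tetramethoxybenzaldehyde F6. Baeyer–Villiger oxidation with mCPBA in CH2Cl2 gives 2,3,4,5-tetramethoxyphenyl formate F7, in which the phenol stays masked while oxidant is present. Methanolysis with K2CO3 in MeOH after the peracid has been washed out gives 4.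

## Further compounds

F1 | step 5 | 1-bromo-5-methoxy-2,4-bis(methoxymethoxy)benzene | COCOc1cc(OCOC)c(OC)cc1Br
F2 | step 5 | 2-[5-methoxy-2,4-bis(methoxymethoxy)phenyl]-5,6,7,8-tetramethoxy-4H-chromen-4-one | COCOc1cc(OCOC)c(OC)cc1-c1cc(=O)c2c(OC)c(OC)c(OC)c(OC)c2o1
F3 | step 2 | 1,2,3,4-tetramethoxy-5-(methoxymethoxy)benzene | COCOc1cc(OC)c(OC)c(OC)c1OC
F4 | step 2 | [6-(methoxymethoxy)-2,3,4,5-tetramethoxyphenyl]lithium | [Li]c1c(OCOC)c(OC)c(OC)c(OC)c1OC
F5 | step 2 | 1-[2,3,4,5-tetramethoxy-6-(methoxymethoxy)phenyl]ethan-1-one | CC(=O)c1c(OCOC)c(OC)c(OC)c(OC)c1OC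
F6 | step 1 | 2,3,4,5-tetramethoxybenzaldehyde | COc1cc(C=O)c(OC)c(OC)c1OC
F7 | step 1 | 2,3,4,5-tetramethoxyphenyl formate | COc1cc(OC=O)c(OC)c(OC)c1OC
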